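The target is cut at the C8–vinyl bond into an 8-bromoflavan and a silyl-protected 2-vinylphenol (ring A); the flavan is then cut across its pyran ring C. Since O1–C2–C3–C4 is fused to the phloroglucinol-type ring B at C4a and C8a and C2 is the only stereocentre, ring C is the hetero-[4+2] adduct of styrene and an ortho-quinone methide. One chiral-acid-catalysed operation forms C3–C4 and O1–C2, closes ring C and sets C2 as S. Its precursor is the salicyl alcohol 2-(hydroxymethyl)-3,5-dimethoxyphenol, freshly made from the commercial aldehyde and added slowly to excess styrene.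

Key step: step 2

Assumption: the sense of induction of the imidodiphosphorimidate (IDPi) acid cannot be predicted for this CH2 methide, so the catalyst enantiomer that gives the S flavan is chosen by trial, and the configuration of 5 is to be checked against material from the known-chemistry fallback (ring A = stilbene phenol ring, ring B = benzo ring of the chroman, ring C = pyran ring; flavan numbering).

Step 1
Reactants: 1 2-hydroxy-4,6-dimethoxybenzaldehyde
Product: 2 2-(hydroxymethyl)-3,5-dimethoxyphenol
Conditions: NaBH4 (1.0 equiv), THF/MeOH, 0 °C; pH 7 phosphate buffer work-up, no silica, used within hours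
Reagents that add atoms: none
Why: Borohydride reduction of an aryl aldehyde should give the salicyl alcohol cleanly, and the neutral work-up with immediate use avoids acid-triggered self-condensation of this electron-rich benzylic alcohol.

Step 2
Reactants: 2 2-(hydroxymethyl)-3,5-dimethoxyphenol; 3 styrene
Product: 5 (S)-5,7-dimethoxyflavan [(2S)-5,7-dimethoxy-2-phenylchromane], via ortho-quinone methide 4 (not isolated)
Conditions: IDPi (5 mol %, whichever enantiomer gives the S flavan), styrene (20 equiv), 5 Å MS, CHCl3, −30 °C, 2 added over 10 h by syringe pump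
Reagents that add atoms: none
Why: Proposed new method: the chiral acid protonates the benzylic hydroxyl of 2 and water leaves to give ortho-quinone methide 4, held as a hydrogen-bonded ion pair with the imidodiphosphorimidate anion; the CH2 terminus of styrene then attacks the methide carbon (C3–C4) while the ring-B oxygen captures the developing phenyl-stabilised cation (O1–C2). The closest known reactions are the chiral phosphoric acid catalysed hetero-Diels–Alder reactions of aryl-substituted ortho-quinone methides with styrenes and the racemic acid-promoted flavan synthesis from salicyl alcohols, so what is extrapolated is enantiocontrol at an unsubstituted methide. Ring C closes in an asynchronous inverse-electron-demand hetero-[4+2] mode, the oxa-diene O=C8a–C4a=CH2 adding across the styrene double bond. C2 is set by the confined chiral anion, which blocks one face of the bound methide so that styrene approaches from the open face. The step needs regioselectivity for the 2-phenyl isomer, secured by the phenyl group that stabilises charge at the styrene α-carbon and by the two methoxy groups that let the methide form and polarise at low temperature. It also needs chemoselectivity over Friedel–Crafts alkylation of the electron-rich rings of 2 and 5, which the narrow catalyst pocket, the large excess of styrene and the slow addition of 2 are meant to secure.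

Step 3
Reactants: 5 (S)-5,7-dimethoxyflavan
Product: 6 (S)-8-bromo-5,7-dimethoxyflavan
Conditions: NBS (1.0 equiv), CH2Cl2, −40 → 0 °C, dark
Reagents that add atoms: N-bromosuccinimide, O=C1CCC(=O)N1Br
Why: Electrophilic aromatic bromination of ring B should take C8, which lies between the tied-back ring oxygen and one methoxy group and is less hindered than C6 between two methoxy groups, the selectivity known for NBS and 5,7-dialkoxyflavans; C2 is not touched under these neutral ionic conditions.

Step 4
Reactants: 7 2,6-dimethoxytoluene
Product: 9 3,5-dimethoxy-4-methylphenol, via aryl pinacol boronate 8 (not isolated)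
Conditions: [Ir(OMe)(cod)]2 (1.5 mol %), dtbpy (3 mol %), B2pin2 (1.0 equiv), THF, 80 °C; then 30% aq H2O2, NaOH, 0 °C → rt
Reagents that add atoms: bis(pinacolato)diboron, CC1(C)OB(OC1(C)C)B1OC(C)(C)C(C)(C)O1 (boryl group of 8); hydrogen peroxide, OO (phenolic oxygen of 9)
Why: Iridium-catalysed C–H borylation (Hartwig–Miyaura type) is sterically controlled and should take the only ring C–H of 7 without an ortho substituent (para to the methyl group), and basic peroxide oxidation of the crude boronate then gives the phenol.

Step 5
Reactants: 9 3,5-dimethoxy-4-methylphenol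
Product: 11 6-hydroxy-2,4-dimethoxy-3-methylbenzaldehyde, via hydroxymethyl phenol 10 (not isolated)
Conditions: MgCl2 (1.5 equiv), Et3N (4 equiv), (CH2O)n (7 equiv), MeCN, reflux; aq HCl work-up
Reagents that add atoms: paraformaldehyde (reacting as formaldehyde), C=O
Why: Magnesium-mediated ortho-formylation (Casnati–Skattebøl) delivers formaldehyde within a magnesium phenoxide chelate and oxidises the resulting hydroxymethyl compound by hydride transfer to a second formaldehyde; the two ortho positions of 9 are equivalent and the para position carries the methyl group, so only one aldehyde can form.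

Step 6
Reactants: 11 6-hydroxy-2,4-dimethoxy-3-methylbenzaldehyde
Product: 12 6-[(tert-butyldimethylsilyl)oxy]-2,4-dimethoxy-3-methylbenzaldehyde
Conditions: TBSCl (1.3 equiv), imidazole (2.5 equiv), DMF, rt
Reagents that add atoms: tert-butyldimethylsilyl chloride, CC(C)(C)[Si](C)(C)Cl
Why: Imidazole-promoted silylation masks the phenol so that neither the ylide nor the amine base of the following steps generates a phenoxide, and the group can later be removed with fluoride without acid.

Step 7
Reactants: 12 6-[(tert-butyldimethylsilyl)oxy]-2,4-dimethoxy-3-methylbenzaldehyde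
Product: 13 tert-butyl(2-ethenyl-3,5-dimethoxy-4-methylphenoxy)dimethylsilane
Conditions: Ph3PCH3Br (1.5 equiv), KOtBu (1.4 equiv), THF, 0 °C → rt
Reagents that add atoms: methyltriphenylphosphonium bromide, [Br-].C[P+](c1ccccc1)(c1ccccc1)c1ccccc1
Why: Wittig methylenation with the small, reactive non-stabilised ylide should convert even this hindered, electron-rich aldehyde into the terminal alkene while the aryl silyl ether survives at low temperature.

Step 8
Reactants: 6 (S)-8-bromo-5,7-dimethoxyflavan; 13 tert-butyl(2-ethenyl-3,5-dimethoxy-4-methylphenoxy)dimethylsilane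
Product: 14 tert-butyl{2-[(E)-2-[(2S)-5,7-dimethoxy-2-phenylchroman-8-yl]ethenyl]-3,5-dimethoxy-4-methylphenoxy}dimethylsilane
Conditions: Pd2(dba)3 (2.5 mol %), P(t-Bu)3·HBF4 (10 mol %), Cy2NMe (2 equiv), 1,4-dioxane, 100 °C
Reagents that add atoms: none
Why: Mizoroki–Heck coupling, in which the electron-rich bulky phosphine lets zerovalent palladium insert into the hindered, electron-rich C8–Br bond, the aryl group adds to the unsubstituted CH2 carbon of the alkene and syn β-hydride elimination gives the E-stilbene; no stereocentre is formed and C2 is inert to these conditions.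

Step 9
Reactants: 14 tert-butyl{2-[(E)-2-[(2S)-5,7-dimethoxy-2-phenylchroman-8-yl]ethenyl]-3,5-dimethoxy-4-methylphenoxy}dimethylsilane
Product: 15 2-[(E)-2-[(2S)-5,7-dimethoxy-2-phenylchroman-8-yl]ethenyl]-3,5-dimethoxy-4-methylphenol (target)
Conditions: Bu4NF (1.2 equiv), AcOH (1.2 equiv), THF, 0 °C, argon
Reagents that add atoms: none
Why: Fluoride cleavage of the aryl silyl ether under acetic acid buffering should free the phenol without acid strong enough to cyclise the 2-hydroxystilbene or ionise the benzylic C2–O bond, and without leaving an oxidation-prone phenoxide.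

Compound list
1 | 2-hydroxy-4,6-dimethoxybenzaldehyde | COc1cc(O)c(C=O)c(OC)c1 | starting material
2 | 2-(hydroxymethyl)-3,5-dimethoxyphenol | COc1cc(O)c(CO)c(OC)c1 | intermediate
3 | styrene | C=Cc1ccccc1 | starting material
4 | 3,5-dimethoxy-6-methylidenecyclohexa-2,4-dien-1-one (ortho-quinone methide) | C=C1C(=O)C=C(OC)C=C1OC | intermediate (not isolated)
5 | (S)-5,7-dimethoxyflavan [(2S)-5,7-dimethoxy-2-phenylchromane] | COc1cc(OC)c2c(c1)O[C@H](c1ccccc1)CC2 | intermediate
6 | (S)-8-bromo-5,7-dimethoxyflavan [(2S)-8-bromo-5,7-dimethoxy-2-phenylchromane] | COc1cc(OC)c2c(c1Br)O[C@H](c1ccccc1)CC2 | intermediate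
7 | 2,6-dimethoxytoluene | COc1cccc(OC)c1C | starting material
8 | 2-(3,5-dimethoxy-4-methylphenyl)-4,4,5,5-tetramethyl-1,3,2-dioxaborolane | COc1cc(B2OC(C)(C)C(C)(C)O2)cc(OC)c1C | intermediate (not isolated)
9 | 3,5-dimethoxy-4-methylphenol | COc1cc(O)cc(OC)c1C | intermediate
10 | 2-(hydroxymethyl)-3,5-dimethoxy-4-methylphenol (formed as its magnesium salt) | COc1cc(O)c(CO)c(OC)c1C | intermediate (not isolated)
11 | 6-hydroxy-2,4-dimethoxy-3-methylbenzaldehyde | COc1cc(O)c(C=O)c(OC)c1C | intermediate
12 | 6-[(tert-butyldimethylsilyl)oxy]-2,4-dimethoxy-3-methylbenzaldehyde | COc1cc(O[Si](C)(C)C(C)(C)C)c(C=O)c(OC)c1C | intermediate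
13 | tert-butyl(2-ethenyl-3,5-dimethoxy-4-methylphenoxy)dimethylsilane | COc1cc(O[Si](C)(C)C(C)(C)C)c(C=C)c(OC)c1C | intermediate
14 | tert-butyl{2-[(E)-2-[(2S)-5,7-dimethoxy-2-phenylchroman-8-yl]ethenyl]-3,5-dimethoxy-4-methylphenoxy}dimethylsilane | COc1cc(O[Si](C)(C)C(C)(C)C)c(/C=C/c2c(OC)cc(OC)c3c2O[C@H](c2ccccc2)CC3)c(OC)c1C | intermediate
15 | 2-[(E)-2-[(2S)-5,7-dimethoxy-2-phenylchroman-8-yl]ethenyl]-3,5-dimethoxy-4-methylphenol | COc1cc(O)c(/C=C/c2c(OC)cc(OC)c3c2O[C@H](c2ccccc2)CC3)c(OC)c1C | target

Total step count: 9. Longest linear sequence: 6 steps (steps 4 to 9, from 2,6-dimethoxytoluene); the flavan branch (steps 1 to 3) joins at step 8.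

Steps most likely to fail

Step 2 (labelled step). What may go wrong: weak facial discrimination at the small CH2 methide, alkylation of the electron-rich rings of 2 and 5 by the methide in place of cycloaddition, and acid-initiated oligomerisation of styrene. The fallback uses known chemistry only, sets out from 1 and returns at 5. Wittig olefination of 1 with the stabilised ylide Ph3P=CHC(O)Ph in toluene at reflux should give (E)-3-(2-hydroxy-4,6-dimethoxyphenyl)-1-phenylprop-2-en-1-one F1. Hydrogenation of the alkene (H2, Pd/C, EtOAc, stopped after one equivalent) should give 3-(2-hydroxy-4,6-dimethoxyphenyl)-1-phenylpropan-1-one F2. Asymmetric transfer hydrogenation with RuCl[(R,R)-TsDPEN](p-cymene) in HCO2H/Et3N should give (R)-2-(3-hydroxy-3-phenylpropyl)-3,5-dimethoxyphenol F3. Mitsunobu ring closure (PPh3, DIAD, THF, 0 °C), in which the phenol oxygen displaces the activated benzylic hydroxyl with inversion, then gives the S flavan 5.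

Step 8. What may go wrong: slow oxidative addition at the doubly ortho-substituted, electron-rich C–Br bond, aryl transfer to the internal alkene carbon, or loss of the silyl group followed by polymerisation of the vinylphenol. The fallback replaces the Heck reaction by a Suzuki–Miyaura coupling with preformed E geometry; it sets out from 12 and 6 and returns at 14. A boron-Wittig reaction of 12 with CH2(Bpin)2 and LiTMP (lithium 2,2,6,6-tetramethylpiperidide) in THF at −78 → 0 °C should give tert-butyl{3,5-dimethoxy-4-methyl-2-[(E)-2-(4,4,5,5-tetramethyl-1,3,2-dioxaborolan-2-yl)ethenyl]phenoxy}dimethylsilane F4. Coupling of F4 with 6 (Pd(OAc)2, SPhos, K3PO4, toluene/H2O, 80 °C) gives 14.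

Step 3. What may go wrong: attack of bromine at C6 beside C8, or a second bromination. The fallback places the bromine before ring C is built; it sets out from 1 and returns at 6. NBS with catalytic i-Pr2NH in CH2Cl2, conditions that direct bromine ortho to a phenolic hydroxyl, should give 3-bromo-2-hydroxy-4,6-dimethoxybenzaldehyde F5, the position to be confirmed by NOE from the remaining ring proton to both methoxy groups. NaBH4 reduction as in step 1 gives 2-bromo-6-(hydroxymethyl)-3,5-dimethoxyphenol F6. The cycloaddition of step 2 with styrene then runs through 2-bromo-3,5-dimethoxy-6-methylidenecyclohexa-2,4-dien-1-one F7 and delivers 6 directly, the bromine also lowering the tendency of the ring to self-alkylate.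

Further compounds
F1 | step 2 | (E)-3-(2-hydroxy-4,6-dimethoxyphenyl)-1-phenylprop-2-en-1-one | COc1cc(O)c(/C=C/C(=O)c2ccccc2)c(OC)c1
F2 | step 2 | 3-(2-hydroxy-4,6-dimethoxyphenyl)-1-phenylpropan-1-one | COc1cc(O)c(CCC(=O)c2ccccc2)c(OC)c1
F3 | step 2 | (R)-2-(3-hydroxy-3-phenylpropyl)-3,5-dimethoxyphenol | COc1cc(O)c(CC[C@@H](O)c2ccccc2)c(OC)c1
F4 | step 8 | tert-butyl{3,5-dimethoxy-4-methyl-2-[(E)-2-(4,4,5,5-tetramethyl-1,3,2-dioxaborolan-2-yl)ethenyl]phenoxy}dimethylsilane | COc1cc(O[Si](C)(C)C(C)(C)C)c(/C=C/B2OC(C)(C)C(C)(C)O2)c(OC)c1C
F5 | step 3 | 3-bromo-2-hydroxy-4,6-dimethoxybenzaldehyde | COc1cc(OC)c(C=O)c(O)c1Br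
F6 | step 3 | 2-bromo-6-(hydroxymethyl)-3,5-dimethoxyphenol | COc1cc(OC)c(CO)c(O)c1Br
F7 | step 3 | 2-bromo-3,5-dimethoxy-6-methylidenecyclohexa-2,4-dien-1-one | C=C1C(=O)C(Br)=C(OC)C=C1OC
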